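All runs were computed on assumed constants, noise included.

Whether this flask can be stopped at 15 h with 40 µM of free catalyst is judged here by the number of half-lives of the substrates that fit into that time.

in all of them: left-handed substrate 0.020 M; right-handed substrate 0.020 M; gas 1.1 mM (held); racemization catalyst 0.40 mM
- summer: free catalyst 60 µM; run made earlier
- flask: free catalyst 40 µM; time 15 h

- summer (time / h: left-handed product / %, right-handed product / %, left-handed substrate / %): 0.250: 4.0, 1.7, 47.4; 0.500: 4.9, 2.3, 45.3; 1.33: 14.5, 7.4, 37.5; 3.00: 24.7, 16.3, 26.1

(scatter of a reading: 1 percentage point)

- free catalyst is single-handed; left-handed substrate and right-handed substrate are mirror images of each other, charged as a racemate, each of them at the stated concentration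
- at the start none of the gas is in solution
- an excess is the difference of the two amounts in percent of their sum
- an excess is below zero if the other one leads
- no earlier run changes the charge of free catalyst; that part of a forecast is a guess

- excess of left-handed product over right-handed product in the product at 1.5 h
- excess of left-handed product over right-handed product in the product at 15 h
- part of the left-handed substrate and right-handed substrate charged together that has reacted at 15 h

Turned round, the question is what a flask needs for nearly all of the two substrates to have reacted by 15 h. Each half-life halves what is left, so it needs 5 half-lives, each of 3.00 h. The summer run, read as pseudo-first-order in the two substrates together, has 41.0% reacted at 3.00 h, which gives a reading of 3.94 h for the half-life at 60 µM of free catalyst. The reckoning here scales that reading inversely with the charge, which is a guess: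

half-life in this flask = 5.91 h

half-lives in 15 h = 2.54

This 2.54, the half-life count, is the time allowed divided by the half-life. The reckoned half-life of this flask is about twice the one needed, longer than it, so the reckoning leaves 17.2% unreacted and gives 82.8% reacted. The forecast, “Assuming rate proportional to catalyst”, gives excesses of 27% at 1.5 h and 14% at 15 h, with 82% reacted, between 65% and 90%.

The flask gives excesses of 23.6% and 15.5%, with 96.0% reacted, 14 percentage points above the forecast.

    gas ⇌ partner, rate k1*(csat - [partner]) (kL = 0.140 min⁻¹)
    partner + free catalyst + left-handed substrate → free catalyst + left-handed product (k = 1.50 × 10⁵ M⁻² min⁻¹)
    partner + free catalyst + right-handed substrate → free catalyst + right-handed product (k = 89000 M⁻² min⁻¹)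
    left-handed substrate + racemization catalyst ⇌ right-handed substrate + racemization catalyst, rate k4*[racemization catalyst]*[left-handed substrate] forward; the back reaction follows from the equilibrium constant (k = 9.50 M⁻¹ min⁻¹)
    partner + racemization catalyst → spent catalyst (k = 2.00 M⁻¹ min⁻¹)

In this flask partner stands at 5.19 × 10⁻⁴ M after 1.50 h and at twice that, 0.00104 M, after 15.0 h. The 96.0% reacted in this flask amounts to 4.65 half-lives against the reckoned 2.54. The neighbour flask with 2.4 × 10⁻⁵ M of free catalyst is reckoned the same way at 1.52 half-lives, and its 87.0% reacted amounts to 2.94 half-lives.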